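It is easy to take the isomer for a slow leak that drains the target for as long as you wait, but in this flask the leak has a stop.

solid substrate 0.10 M; gas 11 mM (held); time 80 min

    target ⇌ isomer of the product (K1 = 0.58, k1 = 0.016 min⁻¹)
    2 dissolved substrate → side product (k2 = 0.19 M⁻¹ min⁻¹)
    solid product ⇌ target, rate k3*(cs3 - [target]) while solid is left; crystals form when [target] > cs3 (cs3 = 36 mM, k3 = 0.67 min⁻¹)
    gas ⇌ coupling partner, rate k4*(csat - [coupling partner]) (k4 = 0.71 min⁻¹, csat = 11 mM)
    dissolved substrate + coupling partner → target (k5 = 20 M⁻¹ min⁻¹)
    solid substrate ⇌ dissolved substrate, rate k6*(cs6 - [dissolved substrate]) while solid is left; crystals form when [dissolved substrate] > cs6 (cs6 = 17 mM, k6 = 0.24 min⁻¹)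

- percent here means solid substrate units held: one side product counts as two
- what is said of target includes solid product
- two of one species on the left: rate k times its square, two consumed each time
- solid substrate, solid product is a solid; its amount is given per volume of the solution
- at the start none of coupling partner is dissolved
- at the start none of the solid substrate is in solution
- run time (flask): 80 min

* the target and solid product together standing at 80 min, as a percentage of the solid substrate charged
* the change that raises the amount of target and solid product together at 80 min, in percent of the solid substrate charged most ("none" if none brings more than 2 percentage points) (eta / gamma / delta / theta / none)
* amount of target and solid product together at 80 min, in percent of the solid substrate charged, after theta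

- eta: doubling the dissolution coefficient of step 3, all else as stated
- gamma: doubling the saturation concentration of gas, all else as stated
- delta: doubling the solubility in step 3, all else as stated
- theta: doubling the solubility in step 6, all else as stated

Follow one molecule and ask, at each fork, how often per minute it takes each way. The first row is a pseudo-first-order constant, the coupling rate constant times the concentration of coupling partner. The second is the pairing rate constant times the concentration of dissolved substrate, doubled since two go at each turn. The last two rows are plain first-order constants with no partner. I take coupling partner at its saturation 11 mM and dissolved substrate at its solubility 17 mM.

| Way | Frequency per molecule |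
|---|---|
| dissolved substrate couples | 0.220 min⁻¹ |
| dissolved substrate pairs | 0.00646 min⁻¹ |
| target turns to isomer | 0.016 min⁻¹ |
| isomer turns back | 0.0276 min⁻¹ |

Read the first two rows against each other. Coupling is much faster than pairing, so the chance p of ending as side product is fp/(fc+fp), or 2.85%.

The last two rows together give a relaxation half-life of 15.9 min, short against the 80 min run, so isomer can follow dissolved target towards K1 times its concentration. While crystals of solid product stand, dissolved target sits near its solubility 36 mM. That gives the isomer ceiling: K1 times the solubility of target, divided by the charge, 20.9%.

I therefore commit to 76.3% for y, on the low side if isomer is still climbing at 80 min. Theta doubles the pairing row, so p becomes 5.55% and I expect 73.5%. Gamma doubles the coupling row and gains me 1.4 percentage points, under the 2 points mark. Eta does not enter the ceiling, and delta raises it, so I answer none.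

The forecast gave 80%, none and 76% after theta, higher than mine, holding that “the main loss is about 18% to the isomer”.

The flask gives 80.2%, none, and 77.3% after theta, with gamma at 1.1 points and delta at −12 points. In the neighbour charged with 0.040 M, the ceiling over its own charge is 52.2%, above the equilibrium share K1/(1+K1) of 36.7%; that neighbour reads solid product 0% and isomer 33.8%. The flask itself is not quite at rest after 80.0 min: solid substrate stands at 0%, but isomer at 17.8% is under the ceiling. After 800 min, isomer reads 20.9%, side product remains 1.97%, and target with solid product has slipped to 77.2%.

The rate constants are invented; what happens was integrated by code.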